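**Remark on the chemistry:** the target is read as catechin-(4α→8)-catechin-(4α→6)-catechin: all three units 2R,3S, top C4 (S) bonded to C8 of the middle unit, middle C4 (R) bonded to C6 of the bottom unit. Compounds 8 and 11 are taken as catalogue items. In steps 7 and 11 the antipode of the bisphosphine that gives the 2S flavanone is used; which antipode this is must be established on the first run.

## Structural features

The target is a B-type procyanidin trimer of three (+)-catechin units. Each unit is a chroman with a phloroglucinol ring A, a dihydropyran ring C and a catechol ring B on C2. All units are 2,3-trans; both interflavan bonds are 4α, that is trans to the neighbouring C3 hydroxyl and cis to the C2 aryl group. The eight stereocentres form two contiguous C2–C3–C4 triads (top and middle) and one C2–C3 pair (bottom). Each interflavan bond joins a doubly benzylic sp3 carbon to an aryl carbon flanked by two oxygens, so it is crowded, rotationally hindered and cleaved by acid through the C4 cation. The twelve phenols are oxidised easily and a free 4'-phenol lets C2 epimerise through a quinone methide, so the free oligomer can only be released last and under neutral conditions. The real difficulty is positional and configurational: C6 and C8 of a catechin ring A are both flanked by two oxygens and differ little as nucleophiles, and each C4 must be set trans to C3. The key step exploits the fact that in the top and middle units O3 and H4 lie on the same face of ring C, opposite the C2 aryl group. This is the pattern written by syn addition of H–B across a C3=C4 double bond, so C4 can be sp2 while the interflavan bonds are made.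

## Logic of the disconnections

**27 ⇒ 26.** Thirteen O–CH2Ph bonds are cut (twelve phenolic, one on O3 of the bottom unit). The phenols stay masked until the end because the free oligomer is air- and acid-sensitive. The forward step must be a neutral hydrogenolysis that leaves the C4–aryl bonds intact.

**26 ⇒ 24 (key).** The C3–O and C4–H bonds of the top and middle units are cut, four bonds in all, giving two C3=C4 double bonds. Four stereocentres disappear, each upper unit keeps only C2, and both interflavan bonds become alkenyl–aryl bonds. The forward step must add H and O syn, with oxygen at C3, on the face opposite the C2 aryl group, on both alkenes, without breaking the allylic C2–O1 bond.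

**24 ⇒ 21 + 13.** The C4(top)–C8(middle) bond is cut as an sp2–sp2 cross-coupling. The position on ring A of the middle unit is fixed by the C8 bromine of 21. The forward step must join two hindered carbons below the temperature at which 2H-chromenes lose C2 configuration.

**21 ⇒ 7 + 18.** The C4(middle)–C6(bottom) bond is cut in the same way. The 4→6 connectivity is fixed by the C6 bromine of 7. The forward step must engage the alkenyl triflate of 18 and leave its C8 aryl bromide for the next coupling.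

**13 ⇒ 12 and 18 ⇒ 17.** The C4–O(triflyl) bond is cut to reveal the flavanone. The forward step must trap the C3 enolate before it expels the ring phenoxide.

**12 ⇒ 10 + 11 and 17 ⇒ 16 + 11.** The C2–aryl bond is cut as a catalytic asymmetric conjugate addition to a chromone. This is the only catalyst-set stereocentre of each upper unit.

**10 ⇒ 8 and 16 ⇒ 14 ⇒ 8.** The O1–C2 and C2–C3 bonds of the chromone are cut back to an o-hydroxyacetophenone and a one-carbon reagent. For 16 the C–Br bond is cut at the acetophenone stage, where the position next to the phenol becomes C8.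

**7 ⇒ 5 ⇒ 4 ⇒ 3 ⇒ 2 ⇒ 1.** The bottom unit comes from the chiral pool with both stereocentres. The C6–Br bond is placed after C8 has been blocked by iodine, which is then removed selectively.

## Other disconnections considered

**Alternative 1:** cut each interflavan bond as flavan-4-yl cation plus arene, the route that comes to mind first. A C4-activated protected catechin A1 is ionised by a Lewis acid and captured at C6 of the C8-bromo-capped nucleophile A2 to give dimer A3; a second coupling at C8 of the upper unit of A3 gives the trimer. It is shorter, since all units come from catechin. Its weakness is that position is decided by kinetic preference and capping: the second coupling offers C8 and C6 of the upper unit of A3, and A1 can attack itself. The two C4 centres are set in two separate intermolecular events. The chosen plan fixes both positions by constitution and sets C3 and C4 of two units in one syn addition.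

**Alternative 2:** cut the middle–bottom bond as carbonyl addition. Aryllithium 19 adds to the C4 ketone of protected taxifolin A4 to give carbinol A5, which is deoxygenated by ionic hydrogenation. Position is secure, but hydride should enter the C4 cation trans to the C3 oxygen, as every nucleophile does in this series. That places the aryl group cis to O3 and gives the 4β epimer A6. The chosen plan delivers H4 and O3 to the same face by mechanism.

**Alternative 3:** cut the interflavan bond at a flavylium salt. Nucleophile 3 adds to C4 of flavylium salt A7 to give flav-2-ene A8, and hydroboration then relays C3 and C2 from C4. Here C4 is created by attack on a planar achiral cation from a nucleophile whose stereocentres are remote, so there is no basis for facial control and the relay starts from an uncontrolled centre. The C6/C8 choice is again kinetic and favours C8. The chosen plan runs the relay the other way, from a catalyst-set C2.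

Key step: step 15

## Steps

Flav-3-enes 13, 18, 21 and 24 are handled on triethylamine-deactivated silica and kept from light and acid.

Step 1
Reactants: 1 (+)-catechin
Product: 2 5,7,3',4'-tetra-O-benzyl-(+)-catechin
Conditions: BnBr (4.4 equiv), K2CO3, DMF, 0 °C to rt
Reagents that add atoms: benzyl bromide BrCc1ccccc1
Why: Williamson etherification of the four phenols; carbonate does not deprotonate the C3 hydroxyl and the mild conditions should avoid C2 epimerisation.

Step 2
Reactants: 2 5,7,3',4'-tetra-O-benzyl-(+)-catechin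
Product: 3 3,5,7,3',4'-penta-O-benzyl-(+)-catechin
Conditions: NaH, BnBr, n-Bu4NI (cat.), DMF, 0 °C to rt
Reagents that add atoms: benzyl bromide BrCc1ccccc1
Why: Williamson etherification of the secondary alcohol; this removes the only acidic proton before the organolithium steps.

Step 3
Reactants: 3 3,5,7,3',4'-penta-O-benzyl-(+)-catechin
Product: 4 8-iodo-3,5,7,3',4'-penta-O-benzyl-(+)-catechin
Conditions: NIS (1.05 equiv), CH2Cl2, −30 °C to 0 °C, dark
Reagents that add atoms: N-iodosuccinimide O=C1CCC(=O)N1I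
Why: Electrophilic aromatic iodination of ring A; C8, between the ring oxygen and one benzyloxy group, is less hindered than C6 between two benzyloxy groups, the preference shown by bromination in this substrate class. Iodine serves only as a removable block.

Step 4
Reactants: 4 8-iodo-3,5,7,3',4'-penta-O-benzyl-(+)-catechin
Product: 5 6-bromo-8-iodo-3,5,7,3',4'-penta-O-benzyl-(+)-catechin
Conditions: NBS (1.05 equiv), CH2Cl2, 0 °C
Reagents that add atoms: N-bromosuccinimide O=C1CCC(=O)N1Br
Why: Electrophilic aromatic bromination at C6, the only open position of ring A; ring B is far less activated.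

Step 5
Reactants: 5 6-bromo-8-iodo-3,5,7,3',4'-penta-O-benzyl-(+)-catechin
Product: 7 6-bromo-3,5,7,3',4'-penta-O-benzyl-(+)-catechin, via 8-lithio-6-bromo aryllithium 6 (not isolated)
Conditions: n-BuLi (1.0 equiv), THF, −90 °C, 5 min; then MeOH
Reagents that add atoms: none
Why: Iodine–lithium exchange is much faster than bromine–lithium exchange at low temperature, so only the C8 halogen is replaced; protonation leaves the C6 bromide with C8 free.

Step 6
Reactants: 8 1-[2,4-bis(benzyloxy)-6-hydroxyphenyl]ethanone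
Product: 10 5,7-bis(benzyloxy)-4H-chromen-4-one, via enaminone 9 (not isolated)
Conditions: DMF-DMA, toluene, 100 °C; then conc. HCl, CH2Cl2, rt
Reagents that add atoms: N,N-dimethylformamide dimethyl acetal COC(OC)N(C)C
Why: Enaminone condensation at the acetyl methyl group, then acid-promoted conjugate addition of the phenol and loss of dimethylamine (standard chromone synthesis).

Step 7
Reactants: 10 5,7-bis(benzyloxy)-4H-chromen-4-one; 11 3,4-bis(benzyloxy)phenylboronic acid
Product: 12 (2S)-5,7-bis(benzyloxy)-2-[3,4-bis(benzyloxy)phenyl]chroman-4-one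
Conditions: [Rh(OH)(cod)]2 (3 mol %), MeO-F12-BIPHEP [6,6'-dimethoxybiphenyl-2,2'-diylbis(bis(3,4,5-trifluorophenyl)phosphine), antipode giving 2S] (7 mol %), toluene/H2O 10:1, 40 °C; recrystallisation
Reagents that add atoms: none
Why: Hayashi–Miyaura asymmetric 1,4-addition; the aryl–rhodium species adds to C2 on the enantiotopic face selected by the bisphosphine, setting C2 (S) by catalyst control. Base-free conditions spare the flavanone from retro-oxa-Michael ring opening.

Step 8
Reactants: 12 (2S)-5,7-bis(benzyloxy)-2-[3,4-bis(benzyloxy)phenyl]chroman-4-one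
Product: 13 (2S)-5,7-bis(benzyloxy)-2-[3,4-bis(benzyloxy)phenyl]-2H-chromen-4-yl trifluoromethanesulfonate
Conditions: NaN(SiMe3)2 (1.1 equiv), THF, −78 °C, 10 min; N-(5-chloropyridin-2-yl)triflimide, −78 °C
Reagents that add atoms: N-(5-chloropyridin-2-yl)bis(trifluoromethanesulfonimide) O=S(=O)(N(c1ccc(Cl)cn1)S(=O)(=O)C(F)(F)F)C(F)(F)F
Why: Kinetic enolisation at C3, the only enolisable position, and O-triflation by a reagent that reacts at −78 °C, so the enolate is trapped before it can expel the ring phenoxide; C2 is not touched.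

Step 9
Reactants: 8 1-[2,4-bis(benzyloxy)-6-hydroxyphenyl]ethanone
Product: 14 1-[4,6-bis(benzyloxy)-3-bromo-2-hydroxyphenyl]ethanone
Conditions: NBS (1.0 equiv), CH2Cl2, −10 °C
Reagents that add atoms: N-bromosuccinimide O=C1CCC(=O)N1Br
Why: Electrophilic aromatic bromination ortho to the free phenol and para to a benzyloxy group, the less hindered of the two activated sites; the phenol oxygen later becomes O1, so this carbon becomes C8.

Step 10
Reactants: 14 1-[4,6-bis(benzyloxy)-3-bromo-2-hydroxyphenyl]ethanone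
Product: 16 5,7-bis(benzyloxy)-8-bromo-4H-chromen-4-one, via bromo enaminone 15 (not isolated)
Conditions: DMF-DMA, toluene, 100 °C; then conc. HCl, CH2Cl2, rt
Reagents that add atoms: N,N-dimethylformamide dimethyl acetal COC(OC)N(C)C
Why: Same enaminone condensation and cyclisation as step 6; the only phenol is the one next to bromine, which fixes bromine at C8.

Step 11
Reactants: 16 5,7-bis(benzyloxy)-8-bromo-4H-chromen-4-one; 11 3,4-bis(benzyloxy)phenylboronic acid
Product: 17 (2S)-5,7-bis(benzyloxy)-8-bromo-2-[3,4-bis(benzyloxy)phenyl]chroman-4-one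
Conditions: [Rh(OH)(cod)]2 (3 mol %), MeO-F12-BIPHEP (antipode giving 2S, 7 mol %), toluene/H2O 10:1, 40 °C; recrystallisation
Reagents that add atoms: none
Why: Hayashi–Miyaura asymmetric 1,4-addition as in step 7; monovalent rhodium does not insert into the hindered aryl bromide under these conditions, and C2 (S) is set by the catalyst.

Step 12
Reactants: 17 (2S)-5,7-bis(benzyloxy)-8-bromo-2-[3,4-bis(benzyloxy)phenyl]chroman-4-one
Product: 18 (2S)-5,7-bis(benzyloxy)-8-bromo-2-[3,4-bis(benzyloxy)phenyl]-2H-chromen-4-yl trifluoromethanesulfonate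
Conditions: NaN(SiMe3)2 (1.1 equiv), THF, −78 °C, 10 min; N-(5-chloropyridin-2-yl)triflimide, −78 °C
Reagents that add atoms: N-(5-chloropyridin-2-yl)bis(trifluoromethanesulfonimide) O=S(=O)(N(c1ccc(Cl)cn1)S(=O)(=O)C(F)(F)F)C(F)(F)F
Why: Enol triflate formation as in step 8; the amide base deprotonates C3 faster than it attacks the aryl bromide.

Step 13
Reactants: 7 6-bromo-3,5,7,3',4'-penta-O-benzyl-(+)-catechin; 18 (2S)-5,7-bis(benzyloxy)-8-bromo-2-[3,4-bis(benzyloxy)phenyl]-2H-chromen-4-yl trifluoromethanesulfonate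
Product: 21 (2S)-8-bromo-5,7,3',4'-tetrakis(benzyloxy)flav-3-ene bonded through C4 to C6 of 3,5,7,3',4'-penta-O-benzyl-(+)-catechin, via aryllithium 19 (not isolated), via arylzinc chloride 20 (not isolated)
Conditions: 7, n-BuLi (1.05 equiv), THF, −78 °C; ZnCl2 (1.2 equiv), −78 °C to rt; then 18 (0.85 equiv), Pd(PPh3)4 (5 mol %), 45 °C, dark
Reagents that add atoms: none
Why: Bromine–lithium exchange, transmetalation to zinc and Negishi coupling; zerovalent palladium with triphenylphosphine inserts into the alkenyl triflate much faster than into the hindered, electron-rich C8 aryl bromide. The ipso coupling fixes the 4→6 connectivity; no stereocentre is formed.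

Step 14
Reactants: 21 bromo dimer from step 13; 13 (2S)-5,7-bis(benzyloxy)-2-[3,4-bis(benzyloxy)phenyl]-2H-chromen-4-yl trifluoromethanesulfonate
Product: 24 bis(flav-3-ene) trimer: C4 of the top (2S)-flav-3-ene bonded to C8 of the middle (2S)-flav-3-ene whose C4 is bonded to C6 of penta-O-benzyl-(+)-catechin, via aryllithium 22 (not isolated), via arylzinc chloride 23 (not isolated)
Conditions: 21, n-BuLi (1.05 equiv), THF, −78 °C; ZnCl2 (1.2 equiv), −78 °C to rt; then 13 (1.2 equiv), Pd2(dba)3 (2.5 mol %), SPhos (10 mol %), 45 °C, dark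
Reagents that add atoms: none
Why: Second Negishi coupling, now at the only halogen left; a biarylphosphine ligand is used because the new bond has two ortho oxygens on one side and a peri benzyloxy group on the other. The ipso coupling fixes the 4→8 connectivity.

Step 15
Reactants: 24 bis(flav-3-ene) trimer
Product: 26 catechin-(4α→8)-catechin-(4α→6)-catechin tridecabenzyl ether with free 3-OH on the top and middle units, via bis(alkylborane) 25 (not isolated)
Conditions: BH3·THF (10 equiv), THF, 0 °C to rt; then 3 M NaOH, 30% H2O2, 0 °C to rt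
Reagents that add atoms: hydrogen peroxide OO
Why: Hydroboration–oxidation of a trisubstituted cyclic styrene, the reaction type that converts flav-3-enes to 2,3-trans-flavan-3-ols, run here on two such alkenes at once. Borane adds through a concerted four-centre transition state, so H and B arrive on the same face; boron bonds to C3 and hydride to C4 because C4 carries two electron-rich aryl groups that stabilise developing positive charge and is the more hindered carbon. In each 2H-chromene ring the only sp3 carbon, C2, is allylic to C3 and holds its aryl group on the α face, so borane should approach C3 from the β face; boron (then oxygen) ends up trans to the C2 aryl group and the new C4–H on the same β face, which leaves the C4 aryl substituent α and trans to O3. C3 is thus controlled by C2 through facial shielding and C4 by C3 through the syn geometry of the addition, independently in the top and middle units, so four stereocentres follow from two. The C4 aryl group is twisted out of the alkene plane by its two ortho oxygens and shields both faces about equally, so it should not override the bias from C2. Oxidation of the C–B bonds by alkaline peroxide proceeds with retention. No ring is closed in this step. The selectivities needed are boron at C3, β-face attack on both alkenes and survival of the allylic C2–O1 bond, which low temperature and a non-acidic work-up are chosen to protect.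

Step 16
Reactants: 26 tridecabenzyl ether from step 15
Product: 27 catechin-(4α→8)-catechin-(4α→6)-catechin (CNP0178679.4)
Conditions: H2 (1 atm), Pd(OH)2/C, THF/MeOH/H2O, rt; filtration under argon, lyophilisation
Reagents that add atoms: none
Why: Hydrogenolysis of twelve aryl benzyl ethers and one alkyl benzyl ether under neutral conditions; the C4–aryl bonds are C–C bonds and are not cleaved, and no acid or base is present to ionise C4 or epimerise C2.

## Compound list

1 | (+)-catechin, (2R,3S)-2-(3,4-dihydroxyphenyl)chromane-3,5,7-triol | Oc1cc(O)c2c(c1)O[C@H](c1ccc(O)c(O)c1)[C@@H](O)C2 | starting material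
2 | 5,7,3',4'-tetra-O-benzyl-(+)-catechin | c1ccccc1COc1cc(OCc3ccccc3)c2c(c1)O[C@H](c1ccc(OCc3ccccc3)c(OCc3ccccc3)c1)[C@@H](O)C2 | intermediate
3 | 3,5,7,3',4'-penta-O-benzyl-(+)-catechin | c1ccccc1COc1cc(OCc3ccccc3)c2c(c1)O[C@H](c1ccc(OCc3ccccc3)c(OCc3ccccc3)c1)[C@@H](OCc3ccccc3)C2 | intermediate
4 | 8-iodo-3,5,7,3',4'-penta-O-benzyl-(+)-catechin | c1ccccc1COc1cc(OCc3ccccc3)c2c(c1I)O[C@H](c1ccc(OCc3ccccc3)c(OCc3ccccc3)c1)[C@@H](OCc3ccccc3)C2 | intermediate
5 | 6-bromo-8-iodo-3,5,7,3',4'-penta-O-benzyl-(+)-catechin | c1ccccc1COc1c(Br)c(OCc3ccccc3)c2c(c1I)O[C@H](c1ccc(OCc3ccccc3)c(OCc3ccccc3)c1)[C@@H](OCc3ccccc3)C2 | intermediate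
6 | 6-bromo-8-lithio-3,5,7,3',4'-penta-O-benzyl-(+)-catechin | c1ccccc1COc1c(Br)c(OCc3ccccc3)c2c(c1[Li])O[C@H](c1ccc(OCc3ccccc3)c(OCc3ccccc3)c1)[C@@H](OCc3ccccc3)C2 | intermediate
7 | 6-bromo-3,5,7,3',4'-penta-O-benzyl-(+)-catechin | c1ccccc1COc1c(Br)c(OCc3ccccc3)c2c(c1)O[C@H](c1ccc(OCc3ccccc3)c(OCc3ccccc3)c1)[C@@H](OCc3ccccc3)C2 | intermediate
8 | 1-[2,4-bis(benzyloxy)-6-hydroxyphenyl]ethanone | CC(=O)c1c(O)cc(OCc2ccccc2)cc1OCc1ccccc1 | starting material
9 | (E)-1-[2,4-bis(benzyloxy)-6-hydroxyphenyl]-3-(dimethylamino)prop-2-en-1-one | CN(C)/C=C/C(=O)c1c(O)cc(OCc2ccccc2)cc1OCc1ccccc1 | intermediate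
10 | 5,7-bis(benzyloxy)-4H-chromen-4-one | O=c1ccoc2cc(OCc3ccccc3)cc(OCc3ccccc3)c12 | intermediate
11 | 3,4-bis(benzyloxy)phenylboronic acid | OB(O)c1ccc(OCc2ccccc2)c(OCc2ccccc2)c1 | starting material
12 | (2S)-5,7-bis(benzyloxy)-2-[3,4-bis(benzyloxy)phenyl]chroman-4-one | c1ccccc1COc1cc(OCc3ccccc3)c2c(c1)O[C@H](c1ccc(OCc3ccccc3)c(OCc3ccccc3)c1)CC2=O | intermediate
13 | (2S)-5,7-bis(benzyloxy)-2-[3,4-bis(benzyloxy)phenyl]-2H-chromen-4-yl trifluoromethanesulfonate | c1ccccc1COc1cc(OCc3ccccc3)c2c(c1)O[C@H](c1ccc(OCc3ccccc3)c(OCc3ccccc3)c1)C=C2OS(=O)(=O)C(F)(F)F | intermediate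
14 | 1-[4,6-bis(benzyloxy)-3-bromo-2-hydroxyphenyl]ethanone | CC(=O)c1c(O)c(Br)c(OCc2ccccc2)cc1OCc1ccccc1 | intermediate
15 | (E)-1-[4,6-bis(benzyloxy)-3-bromo-2-hydroxyphenyl]-3-(dimethylamino)prop-2-en-1-one | CN(C)/C=C/C(=O)c1c(O)c(Br)c(OCc2ccccc2)cc1OCc1ccccc1 | intermediate
16 | 5,7-bis(benzyloxy)-8-bromo-4H-chromen-4-one | O=c1ccoc2c(Br)c(OCc3ccccc3)cc(OCc3ccccc3)c12 | intermediate
17 | (2S)-5,7-bis(benzyloxy)-8-bromo-2-[3,4-bis(benzyloxy)phenyl]chroman-4-one | c1ccccc1COc1cc(OCc3ccccc3)c2c(c1Br)O[C@H](c1ccc(OCc3ccccc3)c(OCc3ccccc3)c1)CC2=O | intermediate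
18 | (2S)-5,7-bis(benzyloxy)-8-bromo-2-[3,4-bis(benzyloxy)phenyl]-2H-chromen-4-yl trifluoromethanesulfonate | c1ccccc1COc1cc(OCc3ccccc3)c2c(c1Br)O[C@H](c1ccc(OCc3ccccc3)c(OCc3ccccc3)c1)C=C2OS(=O)(=O)C(F)(F)F | intermediate
19 | 6-lithio-3,5,7,3',4'-penta-O-benzyl-(+)-catechin | c1ccccc1COc1c([Li])c(OCc3ccccc3)c2c(c1)O[C@H](c1ccc(OCc3ccccc3)c(OCc3ccccc3)c1)[C@@H](OCc3ccccc3)C2 | intermediate
20 | 6-(chlorozincio)-3,5,7,3',4'-penta-O-benzyl-(+)-catechin | c1ccccc1COc1c([Zn]Cl)c(OCc3ccccc3)c2c(c1)O[C@H](c1ccc(OCc3ccccc3)c(OCc3ccccc3)c1)[C@@H](OCc3ccccc3)C2 | intermediate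
21 | (2S)-8-bromo-5,7,3',4'-tetrakis(benzyloxy)flav-3-ene bonded through C4 to C6 of 3,5,7,3',4'-penta-O-benzyl-(+)-catechin | c1ccccc1COc1cc(OCc3ccccc3)c2c(c1Br)O[C@H](c1ccc(OCc3ccccc3)c(OCc3ccccc3)c1)C=C2c1c(OCc3ccccc3)cc2c(c1OCc3ccccc3)C[C@H](OCc3ccccc3)[C@@H](c1ccc(OCc3ccccc3)c(OCc3ccccc3)c1)O2 | intermediate
22 | 8-lithio analogue of 21 | c1ccccc1COc1cc(OCc3ccccc3)c2c(c1[Li])O[C@H](c1ccc(OCc3ccccc3)c(OCc3ccccc3)c1)C=C2c1c(OCc3ccccc3)cc2c(c1OCc3ccccc3)C[C@H](OCc3ccccc3)[C@@H](c1ccc(OCc3ccccc3)c(OCc3ccccc3)c1)O2 | intermediate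
23 | 8-(chlorozincio) analogue of 21 | c1ccccc1COc1cc(OCc3ccccc3)c2c(c1[Zn]Cl)O[C@H](c1ccc(OCc3ccccc3)c(OCc3ccccc3)c1)C=C2c1c(OCc3ccccc3)cc2c(c1OCc3ccccc3)C[C@H](OCc3ccccc3)[C@@H](c1ccc(OCc3ccccc3)c(OCc3ccccc3)c1)O2 | intermediate
24 | bis(flav-3-ene) trimer: top (2S)-5,7,3',4'-tetrakis(benzyloxy)flav-3-en-4-yl on C8 of middle (2S)-5,7,3',4'-tetrakis(benzyloxy)flav-3-ene, whose C4 is on C6 of penta-O-benzyl-(+)-catechin | c1ccccc1COc1cc(OCc3ccccc3)c2c(c1)O[C@H](c1ccc(OCc3ccccc3)c(OCc3ccccc3)c1)C=C2c1c(OCc3ccccc3)cc(OCc3ccccc3)c2c1O[C@H](c1ccc(OCc3ccccc3)c(OCc3ccccc3)c1)C=C2c1c(OCc3ccccc3)cc2c(c1OCc3ccccc3)C[C@H](OCc3ccccc3)[C@@H](c1ccc(OCc3ccccc3)c(OCc3ccccc3)c1)O2 | intermediate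
25 | bis(C3-boranyl) adduct of 24 (BH2 on the β face at C3 of the top and middle units, H4 on the same face) | c1ccccc1COc1cc(OCc3ccccc3)c2c(c1)O[C@H](c1ccc(OCc3ccccc3)c(OCc3ccccc3)c1)[C@@H](B)[C@@H]2c1c(OCc3ccccc3)cc(OCc3ccccc3)c2c1O[C@H](c1ccc(OCc3ccccc3)c(OCc3ccccc3)c1)[C@@H](B)[C@@H]2c1c(OCc3ccccc3)cc2c(c1OCc3ccccc3)C[C@H](OCc3ccccc3)[C@@H](c1ccc(OCc3ccccc3)c(OCc3ccccc3)c1)O2 | intermediate
26 | catechin-(4α→8)-catechin-(4α→6)-catechin tridecabenzyl ether (all phenols and bottom O3 benzylated; top and middle 3-OH free) | c1ccccc1COc1cc(OCc3ccccc3)c2c(c1)O[C@H](c1ccc(OCc3ccccc3)c(OCc3ccccc3)c1)[C@@H](O)[C@@H]2c1c(OCc3ccccc3)cc(OCc3ccccc3)c2c1O[C@H](c1ccc(OCc3ccccc3)c(OCc3ccccc3)c1)[C@@H](O)[C@@H]2c1c(OCc3ccccc3)cc2c(c1OCc3ccccc3)C[C@H](OCc3ccccc3)[C@@H](c1ccc(OCc3ccccc3)c(OCc3ccccc3)c1)O2 | intermediate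
27 | catechin-(4α→8)-catechin-(4α→6)-catechin (CNP0178679.4) | Oc1cc(O)c2c(c1)O[C@H](c1ccc(O)c(O)c1)[C@@H](O)[C@@H]2c1c(O)cc(O)c2c1O[C@H](c1ccc(O)c(O)c1)[C@@H](O)[C@@H]2c1c(O)cc2c(c1O)C[C@H](O)[C@@H](c1ccc(O)c(O)c1)O2 | target

## Step count and least certain steps

Total step count: 16. Longest linear sequence: 9 steps (steps 1–5, then 13–16).

**Step 15 (key).** Hydroboration of the more crowded top alkene may stop short of completion, since its C4 lies between two ortho-substituted aryl groups. Facial selectivity may erode if the twisted C4 aryl group hinders the β face as much as the C2 aryl group hinders the α face. The C3 borane may also eliminate toward C2–O1 cleavage. Fallback: give up the alkene route for the C4 centres and form both interflavan bonds by Lewis-acid capture of flavan-4-yl cations. It sets out from 2 and 4. Oxidation of 2 with DDQ in the presence of 2-ethoxyethanol gives the 4-(2-ethoxyethoxy) ether F1. TMSOTf at −78 °C with excess 4, whose C8 is blocked by iodine, gives the 4α→6 dimer F2. A second TMSOTf coupling of F1 at C8 of the upper unit of F2 gives the iodine-capped trimer F3. Hydrogenolysis (H2, Pd(OH)2/C, Et3N) removes the benzyl groups and the iodine, and the fallback comes back to the route at 27.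

**Step 11 (and its twin, step 7).** Aryl–rhodium addition may turn over slowly on a chromone deactivated by two alkoxy groups and crowded by the peri benzyloxy group. Protodeboronation of 11 may then outrun addition, and the enantiomeric excess may be too low to upgrade by crystallisation. The step also inherits the bromine position from step 9. Fallback: take C2 and the bromine position from the chiral pool. It sets out from 2. NBS gives the C8 bromide F4, and acetylation gives the 3-acetate F5. DDQ in wet CH2Cl2 gives the C4 alcohol F6, and Dess–Martin oxidation gives the 3-acetoxy-4-ketone F7. SmI2 in THF/MeOH at −78 °C cleaves the α-acetoxy group, and the fallback comes back at 17. The same sequence without the bromination leads from 2 to 12.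

**Step 12 (and its twin, step 8).** The C3 enolate may expel the ring phenoxide (E1cB) before it is triflated. That would give the chalcone and, on reclosure, racemic material. Fallback: avoid the enolate and the cross-coupling together. It sets out from 17 and 19. Transmetalation of 19 with CeCl3 gives the arylcerium reagent F8. Addition of F8 to the ketone of 17 gives the tertiary carbinol F9. Burgess dehydration of F9 under neutral conditions gives the C3=C4 alkene, and the fallback comes back at 21.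

**Step 14 (and step 13).** Transmetalation and reductive elimination may be slow at a bond with three flanking substituents, so that protonation of 23 competes. Prolonged warming may erode the C2 configuration of the 2H-chromenes by reversible electrocyclic ring opening. Fallback: reverse the roles of the partners. It sets out from 13 and 21. Miyaura borylation of 13 (B2pin2, PdCl2(PPh3)2, KOPh, toluene, 50 °C) gives the alkenyl boronate F10. Suzuki–Miyaura coupling of F10 with bromide 21 (Pd(OAc)2, SPhos, K3PO4, THF/H2O, 40 °C) comes back at 24.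

## Further compounds

F1 | step 15 | (2R,3S)-5,7,3',4'-tetra-O-benzyl-4-(2-ethoxyethoxy)catechin (C4 epimers, both ionise to the same cation) | c1ccccc1COc1cc(OCc3ccccc3)c2c(c1)O[C@H](c1ccc(OCc3ccccc3)c(OCc3ccccc3)c1)[C@@H](O)C2OCCOCC
F2 | step 15 | 5,7,3',4'-tetra-O-benzylcatechin-(4α→6)-8-iodo-3,5,7,3',4'-penta-O-benzylcatechin | c1ccccc1COc1cc(OCc3ccccc3)c2c(c1)O[C@H](c1ccc(OCc3ccccc3)c(OCc3ccccc3)c1)[C@@H](O)[C@@H]2c1c(OCc3ccccc3)c(I)c2c(c1OCc3ccccc3)C[C@H](OCc3ccccc3)[C@@H](c1ccc(OCc3ccccc3)c(OCc3ccccc3)c1)O2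
F3 | step 15 | catechin-(4α→8)-catechin-(4α→6)-8-iodocatechin tridecabenzyl ether | c1ccccc1COc1cc(OCc3ccccc3)c2c(c1)O[C@H](c1ccc(OCc3ccccc3)c(OCc3ccccc3)c1)[C@@H](O)[C@@H]2c1c(OCc3ccccc3)cc(OCc3ccccc3)c2c1O[C@H](c1ccc(OCc3ccccc3)c(OCc3ccccc3)c1)[C@@H](O)[C@@H]2c1c(OCc3ccccc3)c(I)c2c(c1OCc3ccccc3)C[C@H](OCc3ccccc3)[C@@H](c1ccc(OCc3ccccc3)c(OCc3ccccc3)c1)O2
F4 | step 11 | 8-bromo-5,7,3',4'-tetra-O-benzyl-(+)-catechin | c1ccccc1COc1cc(OCc3ccccc3)c2c(c1Br)O[C@H](c1ccc(OCc3ccccc3)c(OCc3ccccc3)c1)[C@@H](O)C2
F5 | step 11 | 3-O-acetyl-8-bromo-5,7,3',4'-tetra-O-benzyl-(+)-catechin | c1ccccc1COc1cc(OCc3ccccc3)c2c(c1Br)O[C@H](c1ccc(OCc3ccccc3)c(OCc3ccccc3)c1)[C@@H](OC(C)=O)C2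
F6 | step 11 | 3-O-acetyl-8-bromo-4-hydroxy-5,7,3',4'-tetra-O-benzylcatechin (C4 epimers) | c1ccccc1COc1cc(OCc3ccccc3)c2c(c1Br)O[C@H](c1ccc(OCc3ccccc3)c(OCc3ccccc3)c1)[C@@H](OC(C)=O)C2O
F7 | step 11 | (2R,3R)-3-acetoxy-5,7-bis(benzyloxy)-8-bromo-2-[3,4-bis(benzyloxy)phenyl]chroman-4-one | c1ccccc1COc1cc(OCc3ccccc3)c2c(c1Br)O[C@H](c1ccc(OCc3ccccc3)c(OCc3ccccc3)c1)[C@@H](OC(C)=O)C2=O
F8 | step 12 | 6-(dichlorocerio)-3,5,7,3',4'-penta-O-benzyl-(+)-catechin | c1ccccc1COc1c([Ce](Cl)Cl)c(OCc3ccccc3)c2c(c1)O[C@H](c1ccc(OCc3ccccc3)c(OCc3ccccc3)c1)[C@@H](OCc3ccccc3)C2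
F9 | step 12 | (2S)-8-bromo-5,7,3',4'-tetrakis(benzyloxy)-4-(penta-O-benzylcatechin-6-yl)flavan-4-ol (C4 epimers) | c1ccccc1COc1cc(OCc3ccccc3)c2c(c1Br)O[C@H](c1ccc(OCc3ccccc3)c(OCc3ccccc3)c1)CC2(O)c1c(OCc3ccccc3)cc2c(c1OCc3ccccc3)C[C@H](OCc3ccccc3)[C@@H](c1ccc(OCc3ccccc3)c(OCc3ccccc3)c1)O2
F10 | step 14 | (2S)-5,7-bis(benzyloxy)-2-[3,4-bis(benzyloxy)phenyl]-4-(4,4,5,5-tetramethyl-1,3,2-dioxaborolan-2-yl)-2H-chromene | c1ccccc1COc1cc(OCc3ccccc3)c2c(c1)O[C@H](c1ccc(OCc3ccccc3)c(OCc3ccccc3)c1)C=C2B1OC(C)(C)C(C)(C)O1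
A1 | alternative 1 | 3-O-acetyl-5,7,3',4'-tetra-O-benzyl-4-(2-ethoxyethoxy)catechin (C4 epimers) | c1ccccc1COc1cc(OCc3ccccc3)c2c(c1)O[C@H](c1ccc(OCc3ccccc3)c(OCc3ccccc3)c1)[C@@H](OC(C)=O)C2OCCOCC
A2 | alternative 1 | 8-bromo-3,5,7,3',4'-penta-O-benzyl-(+)-catechin | c1ccccc1COc1cc(OCc3ccccc3)c2c(c1Br)O[C@H](c1ccc(OCc3ccccc3)c(OCc3ccccc3)c1)[C@@H](OCc3ccccc3)C2
A3 | alternative 1 | 3-O-acetyl-5,7,3',4'-tetra-O-benzylcatechin-(4α→6)-8-bromo-3,5,7,3',4'-penta-O-benzylcatechin | c1ccccc1COc1cc(OCc3ccccc3)c2c(c1)O[C@H](c1ccc(OCc3ccccc3)c(OCc3ccccc3)c1)[C@@H](OC(C)=O)[C@@H]2c1c(OCc3ccccc3)c(Br)c2c(c1OCc3ccccc3)C[C@H](OCc3ccccc3)[C@@H](c1ccc(OCc3ccccc3)c(OCc3ccccc3)c1)O2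
A4 | alternative 2 | (2R,3R)-3,5,7-tris(benzyloxy)-2-[3,4-bis(benzyloxy)phenyl]chroman-4-one (penta-O-benzyltaxifolin) | c1ccccc1COc1cc(OCc3ccccc3)c2c(c1)O[C@H](c1ccc(OCc3ccccc3)c(OCc3ccccc3)c1)[C@@H](OCc3ccccc3)C2=O
A5 | alternative 2 | 4-(penta-O-benzylcatechin-6-yl)-3,5,7,3',4'-penta-O-benzylflavan-4-ol from A4 (C4 epimers) | c1ccccc1COc1cc(OCc3ccccc3)c2c(c1)O[C@H](c1ccc(OCc3ccccc3)c(OCc3ccccc3)c1)[C@@H](OCc3ccccc3)C2(O)c1c(OCc3ccccc3)cc2c(c1OCc3ccccc3)C[C@H](OCc3ccccc3)[C@@H](c1ccc(OCc3ccccc3)c(OCc3ccccc3)c1)O2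
A6 | alternative 2 | penta-O-benzylcatechin-(4β→6)-penta-O-benzylcatechin (3,4-cis, wrong C4 epimer) | c1ccccc1COc1cc(OCc3ccccc3)c2c(c1)O[C@H](c1ccc(OCc3ccccc3)c(OCc3ccccc3)c1)[C@@H](OCc3ccccc3)[C@H]2c1c(OCc3ccccc3)cc2c(c1OCc3ccccc3)C[C@H](OCc3ccccc3)[C@@H](c1ccc(OCc3ccccc3)c(OCc3ccccc3)c1)O2
A7 | alternative 3 | 5,7-bis(benzyloxy)-2-[3,4-bis(benzyloxy)phenyl]chromenylium hexafluorophosphate | c1ccccc1COc1cc(OCc3ccccc3)c2ccc(-c4ccc(OCc3ccccc3)c(OCc3ccccc3)c4)[o+]c2c1.F[P-](F)(F)(F)(F)F
A8 | alternative 3 | 5,7,3',4'-tetrakis(benzyloxy)-4-(penta-O-benzylcatechin-6-yl)flav-2-ene (C4 epimers) | c1ccccc1COc1cc(OCc3ccccc3)c2c(c1)OC(c1ccc(OCc3ccccc3)c(OCc3ccccc3)c1)=CC2c1c(OCc3ccccc3)cc2c(c1OCc3ccccc3)C[C@H](OCc3ccccc3)[C@@H](c1ccc(OCc3ccccc3)c(OCc3ccccc3)c1)O2
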